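## Retrosynthetic overview

1. Target ⇐ desilylation and acetylation ⇐ ring A tertiary carbinol from Markovnikov, trans-diaxial oxymercuration of a ring A cyclohexene ⇐ sp3–sp2 Negishi union of a hydrindane CH2ZnI with a ring A enol triflate.
2. Ring A branch (ring formed first): enol triflate ⇐ (S)-4-bromo-3,3-dimethylcyclohexanone ⇐ 1,3 O→C rearrangement of a methylenated bromo-δ-lactone ⇐ catalytic asymmetric bromolactonisation.
3. Hydrindane branch: the five-membered ring is closed last (C1–C2, acid dianion alkylation) on a six-membered ring made in the key new step, a hydroxyl-directed Ti-catalysed enantioselective bromonium cyclisation/etherification of a (2Z,6E)-trienol. That step sets the C–Br, quaternary, ring-fusion and tertiary C–O centres; the bridging ether, later a lactone, masks CH2OH and the tertiary OH.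
4. Trienol ⇐ Still–Gennari (Z) olefination ⇐ aldehyde ⇐ Johnson–Claisen (E) ⇐ methacrolein. Ring order: ring A, six-membered ring, five-membered ring, then fragment union.

Assumption: only species made in one operation and consumed in a later operation of the same step (19, 23) are numbered as non-isolated intermediates; enolates, alkoxides and other transient species of a single operation are not, and metal residues are written as they stand after aqueous work-up.

## Route

Step 1
Reactants: 1 5-methylhex-4-enoic acid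
Product: 2 (5S)-5-bromo-6,6-dimethyloxan-2-one
Conditions: NBS, (DHQD)2PHAL or (DHQ)2PHAL (10 mol %, the pseudo-enantiomer that delivers 2), PhCO2H (10 mol %), CHCl3/hexane 1:1, −40 °C; recrystallise
Reagents that add atoms: N-bromosuccinimide O=C1CCC(=O)N1Br
Why: Catalytic asymmetric bromolactonisation, in which the chiral amine–NBS complex delivers Br+ to one enantiotopic face of the trisubstituted alkene and the carboxyl group opens the bromonium ion anti at the tertiary carbon (6-endo, Markovnikov), setting the (S) C–Br centre.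

Step 2
Reactants: 2 (5S)-5-bromo-6,6-dimethyloxan-2-one
Product: 3 (3S)-3-bromo-2,2-dimethyl-6-methylideneoxane
Conditions: Cp2TiMe2 (2.5 equiv), toluene, 65 °C, dark
Reagents that add atoms: dimethyltitanocene [CH3-].[CH3-].[Ti+4].c1cc[cH-]c1.c1cc[cH-]c1
Why: Petasis methylenation (Cp2Ti=CH2 formed thermally) turns the lactone C=O into the exocyclic enol ether under base-free conditions, so the secondary bromide and its stereocentre are untouched.

Step 3
Reactants: 3 (3S)-3-bromo-2,2-dimethyl-6-methylideneoxane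
Product: 4 (4S)-4-bromo-3,3-dimethylcyclohexan-1-one
Conditions: Me2AlCl (1.2 equiv), CH2Cl2, −78 → −40 °C
Reagents that add atoms: none
Why: Petasis–Ferrier-type 1,3 O→C rearrangement, in which the Lewis acid ionises the tertiary C–O bond with anchimeric help from the neighbouring bromine and the tethered aluminium enolate recloses at the tertiary carbon from the face the oxygen left, so the C–Br centre is retained as (S).

Step 4
Reactants: 4 (4S)-4-bromo-3,3-dimethylcyclohexan-1-one
Product: 5 (4S)-4-bromo-5,5-dimethylcyclohex-1-en-1-yl trifluoromethanesulfonate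
Conditions: LiN(SiMe3)2, THF, −78 °C; then 2-[N,N-bis(trifluoromethylsulfonyl)amino]-5-chloropyridine, −78 → 0 °C
Reagents that add atoms: Comins' reagent FC(F)(F)S(=O)(=O)N(c1ccc(Cl)cn1)S(=O)(=O)C(F)(F)F
Why: Kinetic enolisation occurs at the CH2 remote from the gem-dimethyl group and O-sulfonylation (enol triflate formation) fixes that alkene, while the hindered neopentylic bromide does not alkylate the enolate at −78 °C.

Step 5
Reactants: 6 2-methylprop-2-enal
Product: 7 rac-2-methylhexa-1,5-dien-3-ol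
Conditions: CH2=CHCH2MgBr, Et2O, −78 °C; then H2O
Reagents that add atoms: allylmagnesium bromide C=CC[Mg]Br
Why: Grignard 1,2-addition to the enal gives the secondary allylic alcohol, whose racemic carbinol centre is erased in the next step.

Step 6
Reactants: 7 rac-2-methylhexa-1,5-dien-3-ol
Product: 8 ethyl (4E)-4-methylocta-4,7-dienoate
Conditions: MeC(OEt)3, EtCO2H (5 mol %), 140 °C, EtOH distilled off
Reagents that add atoms: triethyl orthoacetate CC(OCC)(OCC)OCC
Why: Johnson–Claisen rearrangement through a chair transition state with the allyl substituent equatorial gives the (E) trisubstituted alkene.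

Step 7
Reactants: 8 ethyl (4E)-4-methylocta-4,7-dienoate
Product: 9 (4E)-4-methylocta-4,7-dienal
Conditions: iBu2AlH (1.05 equiv), CH2Cl2, −78 °C
Reagents that add atoms: none
Why: Partial hydride reduction of the ester stops at the aluminium hemiacetal at −78 °C and releases the aldehyde on work-up without touching the alkenes.

Step 8
Reactants: 10 methyl 2-[bis(2,2,2-trifluoroethoxy)phosphoryl]acetate
Product: 11 rac-methyl 2-[bis(2,2,2-trifluoroethoxy)phosphoryl]-4-chlorobutanoate
Conditions: NaH (1.0 equiv), DMF, 0 °C; ICH2CH2Cl (3 equiv), 0 → 23 °C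
Reagents that add atoms: 1-chloro-2-iodoethane ClCCI
Why: SN2 C-alkylation of the phosphonoacetate anion at the iodide end, with one equivalent of base and excess dihalide to suppress a second deprotonation and cyclopropane formation (the new CH centre is lost in the next step).

Step 9
Reactants: 9 (4E)-4-methylocta-4,7-dienal; 11 rac-methyl 2-[bis(2,2,2-trifluoroethoxy)phosphoryl]-4-chlorobutanoate
Product: 12 methyl (2Z,6E)-2-(2-chloroethyl)-6-methyldeca-2,6,9-trienoate
Conditions: KN(SiMe3)2, 18-crown-6, THF, −78 °C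
Reagents that add atoms: none
Why: Still–Gennari variant of the Horner–Wadsworth–Emmons olefination, where fast irreversible elimination from the trifluoroethyl phosphonate adduct gives the (Z) enoate with the ester cis to the chain.

Step 10
Reactants: 12 methyl (2Z,6E)-2-(2-chloroethyl)-6-methyldeca-2,6,9-trienoate
Product: 13 (2Z,6E)-2-(2-chloroethyl)-6-methyldeca-2,6,9-trien-1-ol
Conditions: iBu2AlH (2.5 equiv), CH2Cl2, −78 °C
Reagents that add atoms: none
Why: 1,2-Reduction of the enoate gives the (Z) allylic alcohol without changing alkene geometry or touching the alkyl chloride.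

Step 11
Reactants: 13 (2Z,6E)-2-(2-chloroethyl)-6-methyldeca-2,6,9-trien-1-ol
Product: 14 (1S,2S,5R,8S)-2-bromo-1-(2-chloroethyl)-5-methyl-8-(prop-2-en-1-yl)-6-oxabicyclo[3.2.1]octane
Conditions: NBS (1.1 equiv), Ti(OiPr)4 (10 mol %), Schiff-base ligand L (12 mol %), 4 Å MS, hexane/CH2Cl2 4:1, −20 °C
Reagents that add atoms: N-bromosuccinimide O=C1CCC(=O)N1Br
Why: Proposed new method: a hydroxyl-directed catalytic enantioselective bromonium-initiated cation–olefin cyclisation, in which the allylic alcohol binds the chiral tetravalent titanium complex of L (the tridentate Schiff base of 3,5-di-tert-butylsalicylaldehyde and 2-amino-3,3-dimethyl-1,1-diphenylbutan-1-ol; the ligand enantiomer that gives 14 is used) so that Br+ from NBS reaches only the bound (Z)-alkene and only one of its faces; with no external halide present the bromonium ion is opened at its tertiary carbon by the (E)-alkene through a chair transition state (Br equatorial, CH2O–Ti axial because it is cis to the chain, ring-fusion H axial, allyl equatorial) and the tertiary cation is captured by the 1,3-diaxial titanium-bound oxygen, which sets the C–Br, quaternary, ring-fusion and tertiary C–O centres together and releases the catalyst; the closest known reaction types are the titanium–Schiff base catalysed enantioselective bromochlorination of allylic alcohols and hydroxyl-terminated bromonium polyene cyclisations.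

Step 12
Reactants: 14 (1S,2S,5R,8S)-2-bromo-1-(2-chloroethyl)-5-methyl-8-(prop-2-en-1-yl)-6-oxabicyclo[3.2.1]octane
Product: 15 2-[(1S,2S,5R,8S)-2-bromo-1-(2-chloroethyl)-5-methyl-7-oxo-6-oxabicyclo[3.2.1]octan-8-yl]acetic acid
Conditions: RuCl3·xH2O (5 mol %), NaIO4 (8 equiv), CCl4/MeCN/H2O 2:2:3, 23 °C
Reagents that add atoms: sodium periodate [Na+].[O-]I(=O)(=O)=O
Why: Catalytic RuO4 oxidation does two known jobs in one flask, cleaving the terminal alkene to the carboxylic acid and oxidising the only ether CH2 (the other ether carbon is quaternary) to the lactone carbonyl, with no stereocentre touched.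

Step 13
Reactants: 15 2-[(1S,2S,5R,8S)-2-bromo-1-(2-chloroethyl)-5-methyl-7-oxo-6-oxabicyclo[3.2.1]octan-8-yl]acetic acid
Product: 16 (1R,3aS,4S,7R,7aS)-4-bromo-7-hydroxy-7-methyloctahydro-1H-indene-1,3a-dicarboxylic acid 3a,7-lactone
Conditions: LiN(iPr)2 (2.3 equiv), THF/DMPU, −78 → 0 °C; then 1 M HCl
Reagents that add atoms: none
Why: Intramolecular 5-exo-tet alkylation of the carboxylic acid dianion joins C1 to C2; both tethers are equatorial on the lactone-locked chair so the new ring is trans-fused, and the enediolate reacts in the conformer that minimises A(1,3) strain (C7a–H eclipsed), which puts the carboxyl cis to C7a–H and trans to C7, also the more stable trans-1,2 arrangement.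

Step 14
Reactants: 16 (1R,3aS,4S,7R,7aS)-4-bromo-7-hydroxy-7-methyloctahydro-1H-indene-1,3a-dicarboxylic acid 3a,7-lactone
Product: 17 (1R,3aS,4S,7R,7aS)-4-bromo-7-hydroxy-1-(hydroxymethyl)-7-methyloctahydro-1H-indene-3a-carboxylic acid 3a,7-lactone
Conditions: BH3·THF (1.5 equiv), THF, 0 → 23 °C; then H2O
Reagents that add atoms: none
Why: Chemoselective borane reduction of the free carboxylic acid (through the acyloxyborane) leaves the hindered lactone and the alkyl bromide intact.

Step 15
Reactants: 17 (1R,3aS,4S,7R,7aS)-4-bromo-7-hydroxy-1-(hydroxymethyl)-7-methyloctahydro-1H-indene-3a-carboxylic acid 3a,7-lactone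
Product: 18 (1R,3aS,4S,7R,7aS)-4-bromo-7-hydroxy-1-(iodomethyl)-7-methyloctahydro-1H-indene-3a-carboxylic acid 3a,7-lactone
Conditions: I2, PPh3, imidazole, CH2Cl2, 0 → 23 °C
Reagents that add atoms: iodine II
Why: Appel-type iodination of the only hydroxyl group by SN2 displacement of the alkoxyphosphonium ion at the primary carbon.

Step 16
Reactants: 18 (1R,3aS,4S,7R,7aS)-4-bromo-7-hydroxy-1-(iodomethyl)-7-methyloctahydro-1H-indene-3a-carboxylic acid 3a,7-lactone; 5 (4S)-4-bromo-5,5-dimethylcyclohex-1-en-1-yl trifluoromethanesulfonate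
Product: 20 (1S,3aS,4S,7R,7aS)-4-bromo-1-{[(4S)-4-bromo-5,5-dimethylcyclohex-1-en-1-yl]methyl}-7-hydroxy-7-methyloctahydro-1H-indene-3a-carboxylic acid 3a,7-lactone, via alkylzinc iodide 19 (not isolated)
Conditions: Zn dust (activated), LiCl, THF, 40 °C; then 5, PdCl2(dppf) (5 mol %), THF/DMA, 50 °C
Reagents that add atoms: none
Why: Negishi sp3–sp2 cross-coupling, in which zinc inserts only into the primary C–I bond and the zerovalent palladium formed from PdCl2(dppf) adds only to the C–OTf bond, so the lactone and both hindered secondary bromides survive and no stereocentre is formed or touched.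

Step 17
Reactants: 20 (1S,3aS,4S,7R,7aS)-4-bromo-1-{[(4S)-4-bromo-5,5-dimethylcyclohex-1-en-1-yl]methyl}-7-hydroxy-7-methyloctahydro-1H-indene-3a-carboxylic acid 3a,7-lactone
Product: 21 (1S,3aS,4S,7R,7aS)-4-bromo-1-{[(4S)-4-bromo-5,5-dimethylcyclohex-1-en-1-yl]methyl}-3a-(hydroxymethyl)-7-methyloctahydro-1H-inden-7-ol
Conditions: LiBH4 (4 equiv), MeOH (2 equiv), THF, 0 → 45 °C
Reagents that add atoms: none
Why: Hydride reduction opens the lactone to the primary alcohol and the tertiary alcohol without breaking the C7–O bond, and LiBH4 leaves the alkene and the alkyl bromides alone.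

Step 18
Reactants: 21 (1S,3aS,4S,7R,7aS)-4-bromo-1-{[(4S)-4-bromo-5,5-dimethylcyclohex-1-en-1-yl]methyl}-3a-(hydroxymethyl)-7-methyloctahydro-1H-inden-7-ol
Product: 22 (1S,3aS,4S,7R,7aS)-4-bromo-1-{[(4S)-4-bromo-5,5-dimethylcyclohex-1-en-1-yl]methyl}-7-(tert-butyldimethylsilyloxy)-3a-[(tert-butyldimethylsilyloxy)methyl]-7-methyloctahydro-1H-indene
Conditions: TBSOTf (3 equiv), 2,6-lutidine, CH2Cl2, 0 → 23 °C
Reagents that add atoms: tert-butyldimethylsilyl trifluoromethanesulfonate CC(C)(C)[Si](C)(C)OS(=O)(=O)C(F)(F)F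
Why: Silyl triflate silylation protects both the primary and the hindered tertiary hydroxyl group, so that only the ring A oxygen is free when the acetate is installed.

Step 19
Reactants: 22 (1S,3aS,4S,7R,7aS)-4-bromo-1-{[(4S)-4-bromo-5,5-dimethylcyclohex-1-en-1-yl]methyl}-7-(tert-butyldimethylsilyloxy)-3a-[(tert-butyldimethylsilyloxy)methyl]-7-methyloctahydro-1H-indene
Product: 24 (1S,4S)-4-bromo-1-{[(1S,3aS,4S,7R,7aS)-4-bromo-7-(tert-butyldimethylsilyloxy)-3a-[(tert-butyldimethylsilyloxy)methyl]-7-methyloctahydro-1H-inden-1-yl]methyl}-3,3-dimethylcyclohexan-1-ol, via acetoxymercurio adduct 23 (not isolated)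
Conditions: Hg(OAc)2, THF/H2O 1:1, 23 °C; then NaBH4, 3 M NaOH, 0 °C
Reagents that add atoms: water O
Why: Oxymercuration–demercuration (Markovnikov hydration), in which water opens the mercurinium ion anti at the tertiary carbon through a chair transition state with OH and Hg trans-diaxial and the large CH2 substituent equatorial; the alternative with the ring A C–Br bond axial suffers a 1,3-diaxial clash with the axial C–Hg bond, so OH ends cis to Br and the (1S) carbinol is set.

Step 20
Reactants: 24 (1S,4S)-4-bromo-1-{[(1S,3aS,4S,7R,7aS)-4-bromo-7-(tert-butyldimethylsilyloxy)-3a-[(tert-butyldimethylsilyloxy)methyl]-7-methyloctahydro-1H-inden-1-yl]methyl}-3,3-dimethylcyclohexan-1-ol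
Product: 25 (1S,4S)-4-bromo-1-{[(1S,3aS,4S,7R,7aS)-4-bromo-7-(tert-butyldimethylsilyloxy)-3a-[(tert-butyldimethylsilyloxy)methyl]-7-methyloctahydro-1H-inden-1-yl]methyl}-3,3-dimethylcyclohexyl acetate
Conditions: Ac2O, DMAP, Et3N, CH2Cl2, 40 °C
Reagents that add atoms: acetic anhydride CC(=O)OC(C)=O
Why: DMAP-catalysed acylation of the only free hydroxyl group, the axial tertiary ring A alcohol, without touching any stereocentre.

Step 21
Reactants: 25 (1S,4S)-4-bromo-1-{[(1S,3aS,4S,7R,7aS)-4-bromo-7-(tert-butyldimethylsilyloxy)-3a-[(tert-butyldimethylsilyloxy)methyl]-7-methyloctahydro-1H-inden-1-yl]methyl}-3,3-dimethylcyclohexyl acetate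
Product: 26 (1S,4S)-4-bromo-1-{[(1S,3aS,4S,7R,7aS)-4-bromo-7-hydroxy-3a-(hydroxymethyl)-7-methyloctahydro-1H-inden-1-yl]methyl}-3,3-dimethylcyclohexyl acetate
Conditions: HF·pyridine, pyridine, THF, 0 → 23 °C
Reagents that add atoms: none
Why: Fluoride-driven cleavage of both silyl ethers under buffered conditions leaves the tertiary acetate, the tertiary alcohol and both bromides intact and gives the target.

## Compound list

1 | 5-methylhex-4-enoic acid | CC(C)=CCCC(=O)O | starting material
2 | (5S)-5-bromo-6,6-dimethyloxan-2-one | O=C1CC[C@H](Br)C(C)(C)O1 | intermediate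
3 | (3S)-3-bromo-2,2-dimethyl-6-methylideneoxane | C=C1CC[C@H](Br)C(C)(C)O1 | intermediate
4 | (4S)-4-bromo-3,3-dimethylcyclohexan-1-one | O=C1CC[C@H](Br)C(C)(C)C1 | intermediate
5 | (4S)-4-bromo-5,5-dimethylcyclohex-1-en-1-yl trifluoromethanesulfonate | O=S(=O)(OC1=CC[C@H](Br)C(C)(C)C1)C(F)(F)F | intermediate
6 | 2-methylprop-2-enal (methacrolein) | CC(=C)C=O | starting material
7 | rac-2-methylhexa-1,5-dien-3-ol | C=CCC(O)C(C)=C | intermediate
8 | ethyl (4E)-4-methylocta-4,7-dienoate | CCOC(=O)CC/C(C)=C/CC=C | intermediate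
9 | (4E)-4-methylocta-4,7-dienal | O=CCC/C(C)=C/CC=C | intermediate
10 | methyl 2-[bis(2,2,2-trifluoroethoxy)phosphoryl]acetate | COC(=O)CP(=O)(OCC(F)(F)F)OCC(F)(F)F | starting material
11 | rac-methyl 2-[bis(2,2,2-trifluoroethoxy)phosphoryl]-4-chlorobutanoate | COC(=O)C(CCCl)P(=O)(OCC(F)(F)F)OCC(F)(F)F | intermediate
12 | methyl (2Z,6E)-2-(2-chloroethyl)-6-methyldeca-2,6,9-trienoate | COC(=O)/C(CCCl)=C\CC/C(C)=C/CC=C | intermediate
13 | (2Z,6E)-2-(2-chloroethyl)-6-methyldeca-2,6,9-trien-1-ol | OC/C(CCCl)=C\CC/C(C)=C/CC=C | intermediate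
14 | (1S,2S,5R,8S)-2-bromo-1-(2-chloroethyl)-5-methyl-8-(prop-2-en-1-yl)-6-oxabicyclo[3.2.1]octane | C=CC[C@H]1[C@@](CCCl)(C2)[C@@H](Br)CC[C@@]1(C)O2 | intermediate
15 | 2-[(1S,2S,5R,8S)-2-bromo-1-(2-chloroethyl)-5-methyl-7-oxo-6-oxabicyclo[3.2.1]octan-8-yl]acetic acid | OC(=O)C[C@H]1[C@@](CCCl)(C2=O)[C@@H](Br)CC[C@@]1(C)O2 | intermediate
16 | (1R,3aS,4S,7R,7aS)-4-bromo-7-hydroxy-7-methyloctahydro-1H-indene-1,3a-dicarboxylic acid 3a,7-lactone (trans-fused; free CO2H at C1) | OC(=O)[C@@H]1CC[C@]2(C3=O)[C@@H](Br)CC[C@@](C)(O3)[C@@H]12 | intermediate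
17 | (1R,3aS,4S,7R,7aS)-4-bromo-7-hydroxy-1-(hydroxymethyl)-7-methyloctahydro-1H-indene-3a-carboxylic acid 3a,7-lactone | OC[C@@H]1CC[C@]2(C3=O)[C@@H](Br)CC[C@@](C)(O3)[C@@H]12 | intermediate
18 | (1R,3aS,4S,7R,7aS)-4-bromo-7-hydroxy-1-(iodomethyl)-7-methyloctahydro-1H-indene-3a-carboxylic acid 3a,7-lactone | IC[C@@H]1CC[C@]2(C3=O)[C@@H](Br)CC[C@@](C)(O3)[C@@H]12 | intermediate
19 | alkylzinc iodide of 18 (C1–CH2–ZnI; 1R,3aS,4S,7R,7aS; lactone intact) | I[Zn]C[C@@H]1CC[C@]2(C3=O)[C@@H](Br)CC[C@@](C)(O3)[C@@H]12 | intermediate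
20 | (1S,3aS,4S,7R,7aS)-4-bromo-1-{[(4S)-4-bromo-5,5-dimethylcyclohex-1-en-1-yl]methyl}-7-hydroxy-7-methyloctahydro-1H-indene-3a-carboxylic acid 3a,7-lactone | C(C1=CC[C@H](Br)C(C)(C)C1)[C@@H]1CC[C@]2(C3=O)[C@@H](Br)CC[C@@](C)(O3)[C@@H]12 | intermediate
21 | (1S,3aS,4S,7R,7aS)-4-bromo-1-{[(4S)-4-bromo-5,5-dimethylcyclohex-1-en-1-yl]methyl}-3a-(hydroxymethyl)-7-methyloctahydro-1H-inden-7-ol | C(C1=CC[C@H](Br)C(C)(C)C1)[C@@H]1CC[C@]2(CO)[C@@H](Br)CC[C@@](C)(O)[C@@H]12 | intermediate
22 | (1S,3aS,4S,7R,7aS)-4-bromo-1-{[(4S)-4-bromo-5,5-dimethylcyclohex-1-en-1-yl]methyl}-7-(tert-butyldimethylsilyloxy)-3a-[(tert-butyldimethylsilyloxy)methyl]-7-methyloctahydro-1H-indene | C(C1=CC[C@H](Br)C(C)(C)C1)[C@@H]1CC[C@]2(CO[Si](C)(C)C(C)(C)C)[C@@H](Br)CC[C@@](C)(O[Si](C)(C)C(C)(C)C)[C@@H]12 | intermediate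
23 | (1S,2S,4S)-2-(acetoxymercurio)-4-bromo-1-{[(1S,3aS,4S,7R,7aS)-4-bromo-7-(tert-butyldimethylsilyloxy)-3a-[(tert-butyldimethylsilyloxy)methyl]-7-methyloctahydro-1H-inden-1-yl]methyl}-5,5-dimethylcyclohexan-1-ol (OH and Hg trans-diaxial) | O[C@]1(C[C@@H]2CC[C@]3(CO[Si](C)(C)C(C)(C)C)[C@@H](Br)CC[C@@](C)(O[Si](C)(C)C(C)(C)C)[C@@H]23)[C@@H]([Hg]OC(C)=O)C[C@H](Br)C(C)(C)C1 | intermediate
24 | (1S,4S)-4-bromo-1-{[(1S,3aS,4S,7R,7aS)-4-bromo-7-(tert-butyldimethylsilyloxy)-3a-[(tert-butyldimethylsilyloxy)methyl]-7-methyloctahydro-1H-inden-1-yl]methyl}-3,3-dimethylcyclohexan-1-ol | O[C@]1(C[C@@H]2CC[C@]3(CO[Si](C)(C)C(C)(C)C)[C@@H](Br)CC[C@@](C)(O[Si](C)(C)C(C)(C)C)[C@@H]23)CC[C@H](Br)C(C)(C)C1 | intermediate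
25 | (1S,4S)-4-bromo-1-{[(1S,3aS,4S,7R,7aS)-4-bromo-7-(tert-butyldimethylsilyloxy)-3a-[(tert-butyldimethylsilyloxy)methyl]-7-methyloctahydro-1H-inden-1-yl]methyl}-3,3-dimethylcyclohexyl acetate | CC(=O)O[C@]1(C[C@@H]2CC[C@]3(CO[Si](C)(C)C(C)(C)C)[C@@H](Br)CC[C@@](C)(O[Si](C)(C)C(C)(C)C)[C@@H]23)CC[C@H](Br)C(C)(C)C1 | intermediate
26 | (1S,4S)-4-bromo-1-{[(1S,3aS,4S,7R,7aS)-4-bromo-7-hydroxy-3a-(hydroxymethyl)-7-methyloctahydro-1H-inden-1-yl]methyl}-3,3-dimethylcyclohexyl acetate (CNP0182818.1) | CC(=O)O[C@]1(C[C@@H]2CC[C@]3(CO)[C@@H](Br)CC[C@@](C)(O)[C@@H]23)CC[C@H](Br)C(C)(C)C1 | target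

## Step count and risks

Total steps: 21. Longest linear sequence: 16 steps (6 → 26 through steps 5–7 and 9–21); the ring A branch (steps 1–4) joins at step 16 and the phosphonate (step 8) at step 9.

The three steps most likely to fail:

Step 3 (Lewis-acid 1,3 O→C rearrangement). The risks are E1 loss of a methyl proton or attack of the enolate at the secondary carbon of the bromonium ion. The fallback is a stepwise Mukaiyama–Reetz tert-alkylation that sets out from lactone 2 and comes back at ketone 4. MeLi (1 equiv, THF, −78 °C) adds once to 2 to give (5S)-5-bromo-6-hydroxy-6-methylheptan-2-one F1, in equilibrium with its cyclic hemiketal. LiN(iPr)2 (2.2 equiv) with Me3SiCl as internal quench at −78 °C silylates the alkoxide and the kinetic methyl enolate to give (5S)-5-bromo-6-methyl-2,6-bis[(trimethylsilyl)oxy]hept-1-ene F2. TiCl4 in CH2Cl2 at −78 °C then ionises the tertiary silyl ether with bromine participation and the silyl enol ether alkylates the tertiary carbon, giving 4.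

Step 11 (the proposed new cyclisation). The risks are bromination of the unbound (E)-alkene, direct attack of the alkoxide on the bromonium ion, or low enantioselectivity. The fallback uses known chemistry, sets out from trienol 13 and comes back at 14. Sharpless asymmetric epoxidation (Ti(OiPr)4, L-(+)-diethyl tartrate, tBuOOH, 4 Å MS, CH2Cl2, −20 °C) gives [(2S,3R)-2-(2-chloroethyl)-3-[(3E)-3-methylhepta-3,6-dien-1-yl]oxiran-2-yl]methanol F3. Ti(OiPr)4-mediated opening at C3 with bromide (Et2NH·HBr, CH2Cl2, 0 °C, inversion) gives (2S,3S,6E)-3-bromo-2-(2-chloroethyl)-6-methyldeca-6,9-diene-1,2-diol F4. Ionisation of the tertiary hydroxyl group of F4 (TfOH 10 mol %, HFIP, −20 °C) regenerates the same enantiopure bromonium ion by anchimeric assistance; it cyclises through the same chair and is captured by the primary hydroxyl group to give 14.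

Step 13 (acid dianion ring closure). The risks are a sluggish displacement of the primary chloride and kinetic rather than thermodynamic control at C1. The fallback closes the ring through an aldehyde enolate under equilibrating conditions, sets out from acid 15 and comes back at alcohol 17. BH3·THF reduces the acid to (1S,2S,5R,8S)-2-bromo-1-(2-chloroethyl)-8-(2-hydroxyethyl)-5-methyl-6-oxabicyclo[3.2.1]octan-7-one F5. Dess–Martin periodinane gives 2-[(1S,2S,5R,8S)-2-bromo-1-(2-chloroethyl)-5-methyl-7-oxo-6-oxabicyclo[3.2.1]octan-8-yl]acetaldehyde F6. KOtBu with catalytic NaI in tBuOH/THF at 0 → 23 °C effects intramolecular α-alkylation and equilibrates C1 to (1R,3aS,4S,7R,7aS)-4-bromo-1-formyl-7-hydroxy-7-methyloctahydro-1H-indene-3a-carboxylic acid 3a,7-lactone F7. NaBH4 in MeOH at 0 °C reduces only the aldehyde and gives 17.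

## Further compounds

F1 | step 3 | (5S)-5-bromo-6-hydroxy-6-methylheptan-2-one | CC(=O)CC[C@H](Br)C(C)(C)O
F2 | step 3 | (5S)-5-bromo-6-methyl-2,6-bis[(trimethylsilyl)oxy]hept-1-ene | C=C(O[Si](C)(C)C)CC[C@H](Br)C(C)(C)O[Si](C)(C)C
F3 | step 11 | [(2S,3R)-2-(2-chloroethyl)-3-[(3E)-3-methylhepta-3,6-dien-1-yl]oxiran-2-yl]methanol | O1[C@@](CCCl)(CO)[C@H]1CC/C(C)=C/CC=C
F4 | step 11 | (2S,3S,6E)-3-bromo-2-(2-chloroethyl)-6-methyldeca-6,9-diene-1,2-diol | O[C@@](CCCl)(CO)[C@@H](Br)CC/C(C)=C/CC=C
F5 | step 13 | (1S,2S,5R,8S)-2-bromo-1-(2-chloroethyl)-8-(2-hydroxyethyl)-5-methyl-6-oxabicyclo[3.2.1]octan-7-one | OCC[C@H]1[C@@](CCCl)(C2=O)[C@@H](Br)CC[C@@]1(C)O2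
F6 | step 13 | 2-[(1S,2S,5R,8S)-2-bromo-1-(2-chloroethyl)-5-methyl-7-oxo-6-oxabicyclo[3.2.1]octan-8-yl]acetaldehyde | O=CC[C@H]1[C@@](CCCl)(C2=O)[C@@H](Br)CC[C@@]1(C)O2
F7 | step 13 | (1R,3aS,4S,7R,7aS)-4-bromo-1-formyl-7-hydroxy-7-methyloctahydro-1H-indene-3a-carboxylic acid 3a,7-lactone | O=C[C@@H]1CC[C@]2(C3=O)[C@@H](Br)CC[C@@](C)(O3)[C@@H]12
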